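## The problem

Compound 22 (C24H18O11) is built from four phloroglucinol units: rings A, B and C are joined by two diaryl ether oxygens, and ring C is joined to ring D by a carbon–carbon biaryl bond. It has no stereocentre. The C–D axis carries four ortho oxygens, but ring D is a symmetric 2,4,6-trihydroxyphenyl group, so the target has no atropisomers and nothing in the molecule can direct anything else. Both difficult connections sit on ring C (C1 bears the oxygen to ring B, C2, C4 and C6 bear hydroxyls, C5 bears ring D). The C5 biaryl bond lies between the C4 and C6 oxygens and faces two more ortho oxygens on ring D, and the C1 ether oxygen lies between the C2 and C6 oxygens. On rings A, B and D all oxygens are mutually meta, a pattern that electrophilic substitution does not deliver, so each ring must be bought or built with its oxygens in place. The nine free phenols, above all the 1,2,4-trioxygenated ring C, are oxidised by air under neutral or basic conditions, so they stay masked until the last step and are released under acidic, anaerobic conditions. The enabling feature is ring D: C1 carries ring C, C2, C4 and C6 carry oxygen and C3 and C5 carry hydrogen, which is the pattern of an arylketene (C1–C2) that has taken up two alkoxyacetylenes (C6–C5 and C4–C3), so ring D can be grown on ring C from an arylacetic acid instead of being coupled to it.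

## Retrosynthesis

**Unmasking (22 from 21).** Only O–alkyl bonds are cut. Phenol 21 carries six methyl ethers on rings A to C and two ethyl ethers plus one free hydroxyl on ring D. Alkyl ethers are preferred to benzyl or silyl groups because they survive the copper catalysis, the bases and the 90 °C thermolysis upstream, and the ethyl groups come with the simplest commercial alkoxyacetylene. The forward step must cleave eight ethers in one operation without breaking the diaryl ethers.

**Ring D (21 from 13 and two molecules of 14).** The ring D bonds C1–C6, C2–C3 and C4–C5 are cut (C1 bears ring C, C2 bears the hydroxyl). What remains is the arylketene derived from acid chloride 13 and two molecules of ethoxyacetylene 14. The neighbouring cut, the C–D biaryl bond, would demand a cross-coupling that creates a biaryl with four ortho oxygens from a 2,4,6-trialkoxyphenyl metal species prone to protodemetalation. The ring-forming cut turns that bond into the ordinary aryl–CH2 bond of an arylacetic acid. The precursor has one ring fewer and no biaryl. The forward reaction must add both alkynes with the same orientation and must not lose the ketene intermediates to other pathways.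

**Activation (13 from 12 from 11).** No skeletal bond is cut. The acid chloride is traced to acid 12 and ethyl ester 11. The ester is the form in which the side chain is introduced and carried through the copper chemistry. The acid chloride must be made without reagents that attack the electron-rich rings A and B.

**Ether B–O–C (11 from 7 and 10).** The bond between the ring B carbon and the oxygen is cut, leaving the oxygen on ring C as phenol 7 and ring B as aryl bromide 10. The opposite polarity would need a ring C halide flanked by two methoxy groups as the electrophile and a second, different functionalisation of ring C. The chosen cut uses the oxygen that 2,4,6-trimethoxyphenol already has. The forward coupling must tolerate a di-ortho-substituted phenol and an ester.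

**Ether A–O–B (10 from 8 and 9).** The aryl–oxygen bond on ring B is cut to 3,5-dimethoxyphenol 8 and 1,3-dibromo-5-methoxybenzene 9. The symmetric dibromide supplies the 1,3,5-pattern of ring B directly. The forward reaction must stop at mono-substitution, which an excess of 9 ensures.

**Side chain (7 from 6 from 3 and 4).** The aryl–CH2 bond is cut to aryl bromide 3 and ethyl bromoacetate 4, joined through the zinc reagent 5. This is preferred to formylation and homologation because it installs the two-carbon acid unit in one step. Benzyl ether 6 is then opened to phenol 7 by hydrogenolysis. The coupling must work at a bromide with two ortho methoxy groups.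

**Ring C functionalisation (3 from 2 from 1).** The C–Br bond and the benzyl–O bond are cut. The two free positions of benzyl ether 2 are equivalent, so bromination has no regiochemical question. Benzylation of 2,4,6-trimethoxyphenol 1 protects the oxidation-prone phenol with a group that later leaves without touching the methyl ethers.

## Roads not taken

**Alternative 1:** Both aryl–oxygen bonds of ring B are cut. Ring B enters as the cationic complex [CpRu(η6-1,3-dichloro-5-methoxybenzene)]PF6 A2. Its chlorides are displaced in one pot by SNAr, first by the phenoxide of 8 and then by the phenoxide of 2,2',4,4',6,6'-hexamethoxy-[1,1'-biphenyl]-3-ol A3, giving the CpRu complex A1 of the nonamethyl ether. Photolytic decomplexation and BBr3 would follow.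
- Merits: the metal-activated arene reacts near room temperature, hindered phenoxides are no obstacle, and the first aryloxy group deactivates the ring enough to separate the two substitutions.
- Weak points: ruthenium is stoichiometric, complexation and decomplexation add operations, and A3 still contains the tetra-ortho-oxygenated biaryl, which must be made by cross-coupling. The hardest bond is moved, not removed.
- Comparison: for the ether bonds this road is better than the chosen plan, whose step 6 is a hot copper-catalysed coupling of a hindered phenol. The chosen plan sets against it that no biaryl coupling and no stoichiometric precious metal are needed.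

**Alternative 2:** Ring C is cut at C3–C4 and built by ring expansion of a squaric-acid-derived cyclobutenone. Thermolysis of 4-(1-ethoxyethenyl)-4-(methoxymethoxy)-3-(propan-2-yloxy)-2-(2,4,6-trimethoxyphenyl)cyclobut-2-en-1-one A5 opens the four-membered ring to a dienylketene. 6π closure then gives the ring C phenol A4.
- Merits: the biaryl bond comes from an organolithium addition and not from a coupling, the ring expansion runs at moderate temperature with strong precedent, and the four ring C oxygens emerge differentiated, the methoxymethyl-protected one being the site for ring B.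
- Weak points: the assembly of A5 needs two low-temperature organolithium additions with a regiochemical demand on the second, and acid-labile enol ether and acetal groups have to be carried. The ether to ring B must still be made by copper coupling, now on a phenol buttressed by the finished biaryl, and four kinds of protecting group are in play.
- Comparison: the step count is about the same and the key step is better precedented than the one chosen here. The chosen plan sets against it commercial two-carbon building blocks, a single type of permanent protecting group per ring, and an O-arylation done before the biaryl congestion exists.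

**Alternative 3:** Ring C is cut at C5–C6 and C3–C4 and built by Danheiser benzannulation. The cyclobutenone 4-[3-(3,5-dimethoxyphenoxy)-5-methoxyphenoxy]-3-ethoxycyclobut-2-en-1-one A7 carries rings A and B. It is heated with the ring D siloxyalkyne triisopropyl{[(2,4,6-trimethoxyphenyl)ethynyl]oxy}silane A8 to give the pentasubstituted ring C phenol A6.
- Merits: this is the most convergent road. It avoids the hindered ether coupling and any biaryl coupling, since both congested bonds of ring C are brought in on the two components.
- Weak points: the bimolecular [2+2] step must engage an internal alkyne at the carbon that bears an aryl group with two ortho methoxy groups, the least favourable case for this annulation. A8 requires ynolate chemistry on a hindered ester, and A6 carries ethyl, silyl and methyl ethers that need staged removal.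
- Comparison: on paper it is shorter than the chosen plan. The chosen plan asks the same type of cycloaddition only of the unhindered terminal carbon of ethoxyacetylene, twice, and accepts one copper-catalysed ether coupling as the price.

Key step: step 9

Remark on numbering: in ring D, C1 is bonded to ring C, C2 derives from the ketene carbonyl (the hydroxyl carbon of 21) and C6 is the other ortho carbon. "ArC" in names below is the 3-[3-(3,5-dimethoxyphenoxy)-5-methoxyphenoxy]-2,4,6-trimethoxyphenyl group.

## Route

Step 1
Reactants: 1 2,4,6-trimethoxyphenol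
Product: 2 2-(benzyloxy)-1,3,5-trimethoxybenzene
Conditions: BnBr, K2CO3, DMF, rt, N2
Reagents that add atoms: benzyl bromide, BrCc1ccccc1
Why: Williamson etherification (SN2) of the phenoxide; the benzyl ether shields the oxidation-prone phenol during bromination and cross-coupling and is later removed by hydrogenolysis without touching the methyl ethers.

Step 2
Reactants: 2 2-(benzyloxy)-1,3,5-trimethoxybenzene
Product: 3 1-(benzyloxy)-3-bromo-2,4,6-trimethoxybenzene
Conditions: NBS (1.0 equiv), MeCN, 0 °C, dark
Reagents that add atoms: N-bromosuccinimide, O=C1CCC(=O)N1Br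
Why: Electrophilic aromatic bromination; the two free ring positions are equivalent and each is ortho, ortho and para to a methoxy group, so one equivalent of NBS should give a single monobromide, the first bromine slowing a second substitution.

Step 3
Reactants: 3 1-(benzyloxy)-3-bromo-2,4,6-trimethoxybenzene; 4 ethyl bromoacetate
Product: 6 ethyl 2-[3-(benzyloxy)-2,4,6-trimethoxyphenyl]acetate, via (2-ethoxy-2-oxoethyl)zinc bromide 5 (not isolated)
Conditions: 4, Zn dust (TMSCl-activated), THF, 40 °C; then 3, Pd2(dba)3 (2.5 mol%), XPhos (10 mol%), THF, 65 °C
Reagents that add atoms: none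
Why: Zinc insertion into 4 gives the Reformatsky reagent 5, which is cross-coupled with the aryl bromide under zerovalent palladium catalysis (Negishi-type α-arylation of an ester); the bulky electron-rich biarylphosphine is chosen for oxidative addition and reductive elimination at the di-ortho-methoxy bromide, and the C-bound zinc enolate leaves ester and benzyl ether alone.

Step 4
Reactants: 6 ethyl 2-[3-(benzyloxy)-2,4,6-trimethoxyphenyl]acetate
Product: 7 ethyl 2-(3-hydroxy-2,4,6-trimethoxyphenyl)acetate
Conditions: H2 (1 atm), Pd/C, EtOAc, rt
Reagents that add atoms: none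
Why: Hydrogenolysis of the benzyl aryl ether; the aryl bromide is already consumed, methyl ethers and ester are inert, and the phenol is meta to the side chain so no lactone can form.

Step 5
Reactants: 8 3,5-dimethoxyphenol; 9 1,3-dibromo-5-methoxybenzene
Product: 10 1-bromo-3-(3,5-dimethoxyphenoxy)-5-methoxybenzene
Conditions: 9 (3 equiv), CuI (10 mol%), picolinic acid (20 mol%), K3PO4, DMSO, 90 °C
Reagents that add atoms: none
Why: Ullmann-type copper-catalysed diaryl ether synthesis with an unhindered phenoxide; the excess of the symmetric dibromide keeps double arylation low and is recovered on chromatography.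

Step 6
Reactants: 7 ethyl 2-(3-hydroxy-2,4,6-trimethoxyphenyl)acetate; 10 1-bromo-3-(3,5-dimethoxyphenoxy)-5-methoxybenzene
Product: 11 ethyl 2-{3-[3-(3,5-dimethoxyphenoxy)-5-methoxyphenoxy]-2,4,6-trimethoxyphenyl}acetate
Conditions: CuI (10 mol%), picolinic acid (20 mol%), K3PO4, DMSO, 100 °C, Ar
Reagents that add atoms: none
Why: Second Ullmann-type C–O coupling; the CuI/picolinic acid/K3PO4/DMSO system is the one established for di-ortho-substituted phenols with aryl bromides, the weak base does not enolise the arylacetate, and any ester hydrolysed on the way converges on 12 in step 7.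

Step 7
Reactants: 11 ethyl 2-{3-[3-(3,5-dimethoxyphenoxy)-5-methoxyphenoxy]-2,4,6-trimethoxyphenyl}acetate
Product: 12 2-{3-[3-(3,5-dimethoxyphenoxy)-5-methoxyphenoxy]-2,4,6-trimethoxyphenyl}acetic acid
Conditions: LiOH, THF/MeOH/H2O, rt; then aq. HCl to pH 3
Reagents that add atoms: lithium hydroxide, [Li+].[OH-]
Why: Saponification (BAc2) of an unhindered ethyl ester; diaryl ethers and aryl methyl ethers are inert to aqueous hydroxide.

Step 8
Reactants: 12 2-{3-[3-(3,5-dimethoxyphenoxy)-5-methoxyphenoxy]-2,4,6-trimethoxyphenyl}acetic acid
Product: 13 2-{3-[3-(3,5-dimethoxyphenoxy)-5-methoxyphenoxy]-2,4,6-trimethoxyphenyl}acetyl chloride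
Conditions: 1-chloro-N,N,2-trimethylprop-1-en-1-amine (1.0 equiv), CH2Cl2, 0 °C to rt; concentrated and used crude
Reagents that add atoms: 1-chloro-N,N,2-trimethylprop-1-en-1-amine, CC(C)=C(Cl)N(C)C
Why: The α-chloroenamine converts the acid into its chloride under neutral conditions with an inert amide as the only by-product, avoiding oxalyl or thionyl chloride, which can acylate or chlorinate the phloroglucinol-type rings A and B; exactly one equivalent is used so that no chloroenamine is left to react with the alkyne.

Step 9
Reactants: 13 2-{3-[3-(3,5-dimethoxyphenoxy)-5-methoxyphenoxy]-2,4,6-trimethoxyphenyl}acetyl chloride; 14 ethoxyacetylene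
Product: 21 3'-[3-(3,5-dimethoxyphenoxy)-5-methoxyphenoxy]-4,6-diethoxy-2',4',6'-trimethoxy-[1,1'-biphenyl]-2-ol, via arylketene 15 (not isolated), via 4-aryl-3-ethoxycyclobutenone 16 (not isolated), via vinylketene 17 (not isolated), via 4-alkenyl-3-ethoxycyclobutenone 18 (not isolated), via dienylketene 19 (not isolated), via cyclohexa-2,4-dienone 20 (not isolated)
Conditions: 14 (3 equiv), Et3N (1.2 equiv, slow addition), toluene, 0 °C to rt; filter off Et3NH+Cl−; then 14 (3 equiv), toluene, 90 °C, sealed tube
Reagents that add atoms: none
Why: Et3N dehydrochlorinates 13 to the arylketene 15, whose carbonyl carbon is attacked by the nucleophilic CH carbon of the ynol ether 14 while the aryl-bearing carbon closes onto the ethoxy-bearing carbon, a [2+2] ketene–alkyne cycloaddition that forms the ring D bond C1–C6 and gives cyclobutenone 16. At 90 °C 16 undergoes conrotatory 4π ring opening to the vinylketene 17, which adds a second molecule of 14 with the same polarity (forming C2–C3 and C4–C5) to give 18, and a second 4π opening gives the dienylketene 19, the reversible opening funnelling material through the isomer with a cis central double bond. Ring D is then closed by thermal disrotatory 6π electrocyclisation of 19 between the ketene carbon C2 and the aryl-bearing terminus C1, re-forming the bond opened in the first ring opening, and the cyclohexadienone 20 tautomerises irreversibly to the phenol 21. The closest known reaction types are the cycloaddition of aldoketenes generated in situ with alkoxyacetylenes and the Danheiser benzannulation of cyclobutenones with ynol ethers. No stereocentre survives: the sp3 carbons of 16, 18 and 20 are racemic and are lost on aromatisation, and 21 can at most be a racemic pair of atropisomers, which becomes irrelevant once ring D is symmetric after step 10. The selectivity needed is the regiochemistry of both alkyne additions, and it is secured by the polarisation of 14, whose oxygen makes the terminal carbon the nucleophile towards the ketene carbonyl carbon each time, placing both ethoxy groups meta to the hydroxyl. Chemoselectivity comes from the substrate and the procedure: both ortho positions of ring C carry methoxy groups, so 17 cannot close onto ring C to a naphthol, and slow addition of base into excess alkyne keeps the hindered ketene from dimerising. Removing the ammonium salt before heating keeps acid away from the ynol ether.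

Step 10
Reactants: 21 3'-[3-(3,5-dimethoxyphenoxy)-5-methoxyphenoxy]-4,6-diethoxy-2',4',6'-trimethoxy-[1,1'-biphenyl]-2-ol
Product: 22 3'-[3-(3,5-dihydroxyphenoxy)-5-hydroxyphenoxy]-[1,1'-biphenyl]-2,2',4,4',6,6'-hexol
Conditions: BBr3 (excess), CH2Cl2, −78 °C to rt; H2O quench and work-up under Ar
Reagents that add atoms: none
Why: Lewis-acid-mediated cleavage of aryl alkyl ethers: BBr3 coordinates each ether oxygen and bromide removes the methyl or ethyl group by SN2, while the diaryl ether and biaryl bonds, which have no sp3 carbon on oxygen, are untouched; the acidic, non-oxidising medium and anaerobic work-up protect the polyphenol.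

## Compound list

1 | 2,4,6-trimethoxyphenol | COc1cc(OC)c(O)c(OC)c1 | starting material
2 | 2-(benzyloxy)-1,3,5-trimethoxybenzene | COc1cc(OC)c(OCc2ccccc2)c(OC)c1 | intermediate
3 | 1-(benzyloxy)-3-bromo-2,4,6-trimethoxybenzene | COc1cc(OC)c(OCc2ccccc2)c(OC)c1Br | intermediate
4 | ethyl bromoacetate | CCOC(=O)CBr | starting material
5 | (2-ethoxy-2-oxoethyl)zinc bromide | CCOC(=O)C[Zn]Br | intermediate
6 | ethyl 2-[3-(benzyloxy)-2,4,6-trimethoxyphenyl]acetate | CCOC(=O)Cc1c(OC)cc(OC)c(OCc2ccccc2)c1OC | intermediate
7 | ethyl 2-(3-hydroxy-2,4,6-trimethoxyphenyl)acetate | CCOC(=O)Cc1c(OC)cc(OC)c(O)c1OC | intermediate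
8 | 3,5-dimethoxyphenol | COc1cc(O)cc(OC)c1 | starting material
9 | 1,3-dibromo-5-methoxybenzene | COc1cc(Br)cc(Br)c1 | starting material
10 | 1-bromo-3-(3,5-dimethoxyphenoxy)-5-methoxybenzene | COc1cc(Br)cc(Oc2cc(OC)cc(OC)c2)c1 | intermediate
11 | ethyl 2-{3-[3-(3,5-dimethoxyphenoxy)-5-methoxyphenoxy]-2,4,6-trimethoxyphenyl}acetate | CCOC(=O)Cc1c(OC)cc(OC)c(Oc2cc(OC)cc(Oc3cc(OC)cc(OC)c3)c2)c1OC | intermediate
12 | 2-{3-[3-(3,5-dimethoxyphenoxy)-5-methoxyphenoxy]-2,4,6-trimethoxyphenyl}acetic acid | OC(=O)Cc1c(OC)cc(OC)c(Oc2cc(OC)cc(Oc3cc(OC)cc(OC)c3)c2)c1OC | intermediate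
13 | 2-{3-[3-(3,5-dimethoxyphenoxy)-5-methoxyphenoxy]-2,4,6-trimethoxyphenyl}acetyl chloride | O=C(Cl)Cc1c(OC)cc(OC)c(Oc2cc(OC)cc(Oc3cc(OC)cc(OC)c3)c2)c1OC | intermediate
14 | ethoxyacetylene (ethoxyethyne) | CCOC#C | starting material
15 | 2-ArC-ethen-1-one (arylketene) | O=C=Cc1c(OC)cc(OC)c(Oc2cc(OC)cc(Oc3cc(OC)cc(OC)c3)c2)c1OC | intermediate
16 | 4-ArC-3-ethoxycyclobut-2-en-1-one (racemic) | CCOC1=CC(=O)C1c1c(OC)cc(OC)c(Oc2cc(OC)cc(Oc3cc(OC)cc(OC)c3)c2)c1OC | intermediate
17 | 4-ArC-3-ethoxybuta-1,3-dien-1-one (vinylketene, either alkene geometry) | O=C=CC(OCC)=Cc1c(OC)cc(OC)c(Oc2cc(OC)cc(Oc3cc(OC)cc(OC)c3)c2)c1OC | intermediate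
18 | 3-ethoxy-4-(1-ethoxy-2-ArC-ethenyl)cyclobut-2-en-1-one (racemic) | CCOC1=CC(=O)C1C(OCC)=Cc1c(OC)cc(OC)c(Oc2cc(OC)cc(Oc3cc(OC)cc(OC)c3)c2)c1OC | intermediate
19 | 6-ArC-3,5-diethoxyhexa-1,3,5-trien-1-one (dienylketene, C2 and C5 cis on the central double bond) | O=C=C/C(OCC)=C\C(OCC)=Cc1c(OC)cc(OC)c(Oc2cc(OC)cc(Oc3cc(OC)cc(OC)c3)c2)c1OC | intermediate
20 | 6-ArC-3,5-diethoxycyclohexa-2,4-dien-1-one (racemic) | CCOC1=CC(=O)C(c2c(OC)cc(OC)c(Oc3cc(OC)cc(Oc4cc(OC)cc(OC)c4)c3)c2OC)C(OCC)=C1 | intermediate
21 | 3'-[3-(3,5-dimethoxyphenoxy)-5-methoxyphenoxy]-4,6-diethoxy-2',4',6'-trimethoxy-[1,1'-biphenyl]-2-ol | CCOc1cc(O)c(-c2c(OC)cc(OC)c(Oc3cc(OC)cc(Oc4cc(OC)cc(OC)c4)c3)c2OC)c(OCC)c1 | intermediate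
22 | 3'-[3-(3,5-dihydroxyphenoxy)-5-hydroxyphenoxy]-[1,1'-biphenyl]-2,2',4,4',6,6'-hexol | Oc1cc(O)cc(Oc2cc(O)cc(Oc3c(O)cc(O)c(-c4c(O)cc(O)cc4O)c3O)c2)c1 | target

## Step count and risks

Total step count: 10. Longest linear sequence: 9 steps (1, 2, 3, 4, 6, 7, 8, 9, 10); step 5 is a one-step side branch.

**Step 9 (key step).**
- What may go wrong: the arylketene may be lost to dimerisation or amine-induced oligomerisation before it meets the alkyne. In the thermal stage the cyclobutenone, stabilised as a vinylogous ester, may open slowly, and the vinylketene may be consumed by O-acylation of the product phenol. Raising the temperature to compensate would start the fragmentation of ethoxyacetylene to ketene and ethylene.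
- Remedies within the step: isolate 16 before heating, and treat the crude product briefly with K2CO3/MeOH to cleave any aryl ester.
- Fallback (sets out from 3, returns only at 22): the biaryl is made by cross-coupling instead of ring construction. 1,3,5-Trimethoxybenzene would be lithiated (n-BuLi) and transmetalated with ZnCl2 to (2,4,6-trimethoxyphenyl)zinc chloride F1. Negishi coupling of F1 with 3 (Pd2(dba)3, RuPhos, THF, 70 °C, conditions of the kind used for tetra-ortho-substituted biaryls) would give 3-(benzyloxy)-2,2',4,4',6,6'-hexamethoxy-1,1'-biphenyl F2. Hydrogenolysis (H2, Pd/C) would give 2,2',4,4',6,6'-hexamethoxy-[1,1'-biphenyl]-3-ol F3 (the same compound as A3). Ullmann coupling with 10 under the conditions of step 6 would give 3-[3-(3,5-dimethoxyphenoxy)-5-methoxyphenoxy]-2,2',4,4',6,6'-hexamethoxy-1,1'-biphenyl F4, and BBr3 would convert it into 22.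

**Step 6.**
- What may go wrong: C–O bond formation at a copper phenoxide flanked by two methoxy groups is slow, so conversion may stall while hydrodebromination of 10 and oxidation of the electron-rich phenoxide proceed at 100 °C.
- Fallback (sets out from 10, returns at 11): an oxidative coupling at room temperature. Bromine–lithium exchange on 10 (n-BuLi, THF, −78 °C), quench with B(OiPr)3 and acidic hydrolysis would give [3-(3,5-dimethoxyphenoxy)-5-methoxyphenyl]boronic acid F5. Chan–Lam coupling of F5 with 7 (Cu(OAc)2, pyridine, 4 Å molecular sieves, CH2Cl2, dry air, rt), a method tolerant of di-ortho-substituted phenols and esters, would give 11.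

**Step 3.**
- What may go wrong: transmetalation and reductive elimination at a palladium centre bearing a di-ortho-methoxy aryl group may be slow, letting hydrodebromination and self-condensation of the zinc enolate take over.
- Fallback (sets out from 3, returns at 6): bromine–lithium exchange (n-BuLi, THF, −78 °C) and acylation with diethyl oxalate would give ethyl 2-[3-(benzyloxy)-2,4,6-trimethoxyphenyl]-2-oxoacetate F6. Ionic hydrogenation (Et3SiH, TFA, CH2Cl2, rt), which reduces electron-rich aryl ketones to methylene, would give 6.

**Step 10.**
- What may go wrong: cleavage may be incomplete (partly alkylated mixtures, the ethyl ethers being slowest, with boron-bound intermediates precipitating), and the 1,2,4-trioxygenated ring C may be oxidised during isolation.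
- Fallback (sets out from 21, returns at 22): the crude BBr3 product would be peracetylated at once (Ac2O, pyridine) to the nonaacetate 3'-[3-(3,5-diacetoxyphenoxy)-5-acetoxyphenoxy]-[1,1'-biphenyl]-2,2',4,4',6,6'-hexayl hexaacetate F7, which is stable to air and separable on silica from incompletely dealkylated material. Acid-catalysed methanolysis (HCl in degassed MeOH, rt) would then release 22.

## Further compounds

F1 | step 9 | (2,4,6-trimethoxyphenyl)zinc chloride | COc1cc(OC)c([Zn]Cl)c(OC)c1
F2 | step 9 | 3-(benzyloxy)-2,2',4,4',6,6'-hexamethoxy-1,1'-biphenyl | COc1cc(OC)c(-c2c(OC)cc(OC)c(OCc3ccccc3)c2OC)c(OC)c1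
F3 | step 9 | 2,2',4,4',6,6'-hexamethoxy-[1,1'-biphenyl]-3-ol | COc1cc(OC)c(-c2c(OC)cc(OC)c(O)c2OC)c(OC)c1
F4 | step 9 | 3-[3-(3,5-dimethoxyphenoxy)-5-methoxyphenoxy]-2,2',4,4',6,6'-hexamethoxy-1,1'-biphenyl | COc1cc(OC)cc(Oc2cc(OC)cc(Oc3c(OC)cc(OC)c(-c4c(OC)cc(OC)cc4OC)c3OC)c2)c1
F5 | step 6 | [3-(3,5-dimethoxyphenoxy)-5-methoxyphenyl]boronic acid | COc1cc(cc(Oc2cc(OC)cc(OC)c2)c1)B(O)O
F6 | step 3 | ethyl 2-[3-(benzyloxy)-2,4,6-trimethoxyphenyl]-2-oxoacetate | CCOC(=O)C(=O)c1c(OC)cc(OC)c(OCc2ccccc2)c1OC
F7 | step 10 | 3'-[3-(3,5-diacetoxyphenoxy)-5-acetoxyphenoxy]-[1,1'-biphenyl]-2,2',4,4',6,6'-hexayl hexaacetate | CC(=O)Oc1cc(OC(C)=O)cc(Oc2cc(OC(C)=O)cc(Oc3c(OC(C)=O)cc(OC(C)=O)c(-c4c(OC(C)=O)cc(OC(C)=O)cc4OC(C)=O)c3OC(C)=O)c2)c1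
A1 | alternative 1 | (η5-cyclopentadienyl)ruthenium hexafluorophosphate complex, η6-bound at ring B, of 3-[3-(3,5-dimethoxyphenoxy)-5-methoxyphenoxy]-2,2',4,4',6,6'-hexamethoxy-1,1'-biphenyl | COc1cc(OC)cc(Oc2cc(OC)cc(Oc3c(OC)cc(OC)c(-c4c(OC)cc(OC)cc4OC)c3OC)c2)c1.[CH-]1C=CC=C1.[Ru+2].F[P-](F)(F)(F)(F)F
A2 | alternative 1 | [CpRu(η6-1,3-dichloro-5-methoxybenzene)]PF6 | COc1cc(Cl)cc(Cl)c1.[CH-]1C=CC=C1.[Ru+2].F[P-](F)(F)(F)(F)F
A3 | alternative 1 | 2,2',4,4',6,6'-hexamethoxy-[1,1'-biphenyl]-3-ol | COc1cc(OC)c(-c2c(OC)cc(OC)c(O)c2OC)c(OC)c1
A4 | alternative 2 | 5-ethoxy-4-(methoxymethoxy)-3-(propan-2-yloxy)-2-(2,4,6-trimethoxyphenyl)phenol | Oc1cc(OCC)c(OCOC)c(OC(C)C)c1-c1c(OC)cc(OC)cc1OC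
A5 | alternative 2 | 4-(1-ethoxyethenyl)-4-(methoxymethoxy)-3-(propan-2-yloxy)-2-(2,4,6-trimethoxyphenyl)cyclobut-2-en-1-one (racemic) | CC(C)OC1=C(c2c(OC)cc(OC)cc2OC)C(=O)C1(OCOC)C(=C)OCC
A6 | alternative 3 | 3-[3-(3,5-dimethoxyphenoxy)-5-methoxyphenoxy]-4-ethoxy-2',4',6'-trimethoxy-6-[(triisopropylsilyl)oxy]-[1,1'-biphenyl]-2-ol | CCOc1cc(O[Si](C(C)C)(C(C)C)C(C)C)c(-c2c(OC)cc(OC)cc2OC)c(O)c1Oc1cc(OC)cc(Oc2cc(OC)cc(OC)c2)c1
A7 | alternative 3 | 4-[3-(3,5-dimethoxyphenoxy)-5-methoxyphenoxy]-3-ethoxycyclobut-2-en-1-one (racemic) | CCOC1=CC(=O)C1Oc1cc(OC)cc(Oc2cc(OC)cc(OC)c2)c1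
A8 | alternative 3 | triisopropyl{[(2,4,6-trimethoxyphenyl)ethynyl]oxy}silane | COc1cc(OC)c(C#CO[Si](C(C)C)(C(C)C)C(C)C)c(OC)c1
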